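**The ratio.** Side product per chain is the ratio I follow, and in the closed runs it grows with the chains. If s and u are the fractions of the charge in side product and in chains, s divided by the square of u reads 0.277 at the end of dawn. This side ratio κ, side product over chains squared, is a selectivity factor of my own making. It reads 0.274 at dawn's first reading, so the two ends of dawn read alike.

all flasks: initiator 0.95 mol%

| charge | free monomer | transfer agent | remark | time |
|---|---|---|---|---|
| dusk | 0.30 M | 0.090 M | run made earlier |  |
| dawn | 0.20 M | 0.090 M | run made earlier |  |
| autumn | 0.45 M | 0.090 M | run made earlier |  |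
| summer | 0.30 M | 0.14 M | run made earlier |  |
| birch | 0.30 M | 0.0900 M | one stirred flow tank at steady state, fed with the mixture as stated, mean residence time 15.0 d |  |
| elm | 0.30 M | 0.0900 M | one stirred flow tank at steady state, fed with the mixture as stated, mean residence time 5.0 d |  |
| cedar | 0.30 M | 0.0900 M | everything together in a closed stirred flask, run for 5.0 d | 5.0 d |
| maple | 0.30 M (fed, over 4.00 d) | 0.0900 M | a stirred flask in which free monomer is dosed at a steady rate over 4.00 d without added volume, worked up at 5.0 d | 5.0 d |

| run | time / d | monomer in chains / % | side product / % |
|---|---|---|---|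
| dusk | 0.208 | 64.6 | 11.4 |
| dusk | 0.625 | 79.0 | 16.5 |
| dusk | 1.04 | 78.0 | 17.4 |
| dusk | 1.67 | 78.8 | 16.7 |
| dusk | 2.50 | 79.4 | 17.2 |
| dusk | 3.00 | 78.3 | 17.1 |
| dawn | 0.250 | 57.3 | 9.0 |
| dawn | 0.417 | 71.2 | 13.5 |
| dawn | 0.625 | 75.3 | 15.5 |
| dawn | 1.04 | 78.2 | 17.0 |
| dawn | 1.67 | 79.1 | 17.1 |
| dawn | 3.00 | 78.8 | 17.2 |
| autumn | 0.208 | 73.3 | 14.9 |
| autumn | 0.625 | 79.5 | 17.1 |
| autumn | 1.04 | 79.1 | 16.9 |
| autumn | 1.67 | 78.3 | 16.7 |
| autumn | 2.50 | 78.3 | 17.3 |
| autumn | 3.00 | 79.5 | 17.3 |
| summer | 0.625 | 78.9 | 17.2 |
| summer | 1.25 | 78.0 | 17.9 |
| summer | 1.67 | 78.4 | 17.5 |
| summer | 2.50 | 77.3 | 17.5 |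
| summer | 3.00 | 77.7 | 17.2 |

(readings scatter by 0.5 percentage points)

- in percentages every species weighs as the free monomer in it: one side product counts as two
- the stated concentrations are those of everything mixed, before any reaction; amounts are the same in each set-up
- the numbers in the tables scatter with a standard deviation of 0.5 percentage points
- the feed brings no volume worth counting
- the earlier runs were made in a closed, stirred flask

- order of the set-ups by the share of monomer in chains in all that became monomer in chains or side product, at the outlet or at the end, highest first (birch / elm / cedar / maple)
- share of monomer in chains in all that became monomer in chains or side product, at the outlet or at the end, birch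
- share of monomer in chains in all that became monomer in chains or side product, at the outlet or at the end, elm
- share of monomer in chains in all that became monomer in chains or side product, at the outlet or at the end, cedar
- share of monomer in chains in all that became monomer in chains or side product, at the outlet or at the end, maple

**Monomer charge.** By hand, I take free monomer to enter growth and side reaction alike, so it cancels and κ should stay put. Autumn, charged at 2.25 times dawn, ends at 0.274.

**Transfer agent.** By hand, an agent that stops growth should raise κ. Summer, with 0.14 M against 0.090 M in dusk, ends at 0.285 against 0.279, a gap I cannot read through the scatter. But dusk and summer stand level by about 0.625 d, far shorter than birch's stay of 15.0 d, so these two runs say little about a long stay.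

**The vessel.** If κ holds, a closed flask gives s/u = κu, and with free monomer cancelling, dosing should not change that, so I reckon cedar and maple at 82.2%. If the same κ holds in a tank at steady state, new chains form at the outlet level of u, so s/u = 2κu. With u + s at dusk's 95.4%, that gives u = 69.0% and a share of 72.3%. I put birch last for its stay of 15.0 d, far beyond dusk's last reading at 3.00 d, and I hold both tank figures as high.

**The forecast.** The forecast says 72.6% for birch, 72.8% for elm, 82.2% for cedar and 82% for maple, in the order cedar > maple > elm > birch, and of the tanks it says “every bit of monomer sees the outlet chain level”.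

**The result.** The order is cedar > maple > elm > birch, with birch 47.6%, elm 60.2%, cedar 82.2% and maple 76.6%.

    free monomer + initiator → living end + monomer in chains (k = 7.70 M⁻¹ h⁻¹)
    free monomer + living end → monomer in chains + living end, rate k2*[living end]*[free monomer] (k = 110 M⁻¹ h⁻¹)
    living end + transfer agent → dead chain (kL = 0.0690 M⁻¹ h⁻¹)
    2 free monomer → self-condensation product (k = 0.0430 M⁻¹ h⁻¹)
    free monomer + monomer in chains → side product (k = 0.240 M⁻¹ h⁻¹)

Elm's outlet holds 38.1% side product beside 3.83% free monomer, and its share puts u at 57.6%. The tank rule then returns κ = 0.574, twice the closed-run reading. Maple, with 23.3% side product and u at 76.2%, returns 0.401 by the closed rule, against 0.277 from dawn.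

Readings and results come from a simulation for an exercise; scatter was added.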